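**Retrosynthetic overview**
1. Target ⇐ acetylation of the 16,19-dihydroxy acid ⇐ desilylation and saponification of a (13E)-16-hydroxy enoate.
2. C13–C16 bond: stereoretentive Stille hydroxymethylation of the (E)-enol triflate of a β-keto ester, which fixes the alkene geometry.
3. C13–C14 bond (key fragment union): intermolecular aldol addition of the lithium enolate of ethyl acetate to the C13 aldehyde, then oxidation to the β-keto ester.
4. C13 aldehyde ⇐ Wittig one-carbon homologation of the C12 aldehyde, with Barton–McCombie removal of the C3 hydroxyl on the way.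
5. Rings: none is built. Rings A and B (the trans-decalin with C4, C5, C9, C10 and the 8(17)-methylene) are taken intact from andrographolide by oxidative cleavage of its C12=C13 bond.

Assumption: the SMILES is read as (13E)-16,19-diacetoxy-ent-labda-8(17),13-dien-15-oic acid (C12 cis to CO2H, CH2OAc at C4 cis to the C10 methyl); andrographolide has the same C4, C5, C9 and C10 configurations and is taken as a cheap commercial starting material.

**Step 1**
Reactants: 1 andrographolide
Product: 2 3,19-O-isopropylideneandrographolide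
Conditions: Me2C(OMe)2, PPTS (cat.), toluene/DMSO, 80 °C
Reagents that add atoms: 2,2-dimethoxypropane, COC(C)(C)OC
Why: Acid-catalysed transketalization closes a six-membered 1,3-dioxane across the cis-related 3-OH and 19-OH, leaving the 14-OH free.

**Step 2**
Reactants: 2 3,19-O-isopropylideneandrographolide
Product: 3 3,19-O-isopropylidene-13,14,15,16-tetranor-ent-labd-8(17)-en-12-al
Conditions: KMnO4, THF/H2O, −10 → 0 °C
Reagents that add atoms: potassium permanganate, [K+].[O-][Mn](=O)(=O)=O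
Why: Permanganate oxidative cleavage (syn-dihydroxylation then glycol cleavage) should take the conjugated, electron-poor C12=C13 of the alkylidene lactone faster than the hindered 8(17)-methylene, and no stereocentre is touched.

**Step 3**
Reactants: 3 3,19-O-isopropylidene-13,14,15,16-tetranor-ent-labd-8(17)-en-12-al; 4 (methoxymethyl)triphenylphosphonium chloride
Product: 5 3,19-O-isopropylidene-13-methoxy-14,15,16-trinor-ent-labda-8(17),12-diene (E/Z mixture)
Conditions: 4, KN(SiMe3)2, THF, 0 °C; then 3, −78 → 0 °C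
Reagents that add atoms: none
Why: Wittig methoxymethylenation of an unhindered CH2–CHO adds C13 as a masked aldehyde; the E/Z ratio is irrelevant because the enol ether is solvolysed next.

**Step 4**
Reactants: 5 3,19-O-isopropylidene-13-methoxy-14,15,16-trinor-ent-labda-8(17),12-diene
Product: 6 13,13-dimethoxy-14,15,16-trinor-ent-labd-8(17)-ene-3,19-diol
Conditions: CSA (cat.), MeOH, rt
Reagents that add atoms: methanol, CO
Why: Acid-catalysed addition of methanol to the enol ether gives the dimethyl acetal while transketalization to methanol removes the acetonide; the exocyclic alkene tolerates this mild acid.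

**Step 5**
Reactants: 6 13,13-dimethoxy-14,15,16-trinor-ent-labd-8(17)-ene-3,19-diol
Product: 7 19-(tert-butyldiphenylsilyloxy)-13,13-dimethoxy-14,15,16-trinor-ent-labd-8(17)-en-3-ol
Conditions: TBDPSCl, imidazole, DMF, 0 °C → rt
Reagents that add atoms: tert-butyldiphenylsilyl chloride, CC(C)(C)[Si](Cl)(c1ccccc1)c1ccccc1
Why: Chemoselective silylation: the bulky silyl chloride reacts with the primary 19-OH and not with the secondary 3-OH next to the quaternary C4.

**Step 6**
Reactants: 7 19-(tert-butyldiphenylsilyloxy)-13,13-dimethoxy-14,15,16-trinor-ent-labd-8(17)-en-3-ol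
Product: 9 O-(C3) S-methyl xanthate of 7, via potassium xanthate 8 (not isolated)
Conditions: KN(SiMe3)2, THF, −78 °C; CS2; MeI, −78 → 0 °C
Reagents that add atoms: carbon disulfide, S=C=S; iodomethane, CI
Why: Xanthate formation (first half of the Barton–McCombie deoxygenation) uses the small electrophile CS2, which reaches the hindered alkoxide, and the low temperature suppresses 1,3-silyl migration.

**Step 7**
Reactants: 9 O-(C3) S-methyl xanthate of 7
Product: 10 19-(tert-butyldiphenylsilyloxy)-13,13-dimethoxy-14,15,16-trinor-ent-labd-8(17)-ene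
Conditions: Bu3SnH, AIBN (cat.), toluene, 110 °C
Reagents that add atoms: none
Why: Barton–McCombie radical deoxygenation: the secondary C3 radical is simply reduced by the stannane, and C3 becomes CH2 so no stereocentre is at stake.

**Step 8**
Reactants: 10 19-(tert-butyldiphenylsilyloxy)-13,13-dimethoxy-14,15,16-trinor-ent-labd-8(17)-ene
Product: 11 19-(tert-butyldiphenylsilyloxy)-14,15,16-trinor-ent-labd-8(17)-en-13-al
Conditions: PPTS, acetone/H2O (10:1), 45 °C
Reagents that add atoms: water, O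
Why: Mild acetal hydrolysis frees the C13 aldehyde; the weak buffered acid spares the silyl ether and avoids ene-type closure of the aldehyde onto the 8(17)-methylene.

**Step 9**
Reactants: 11 19-(tert-butyldiphenylsilyloxy)-14,15,16-trinor-ent-labd-8(17)-en-13-al; 12 ethyl acetate
Product: 13 ethyl 19-(tert-butyldiphenylsilyloxy)-13-hydroxy-16-nor-ent-labd-8(17)-en-15-oate (both C13 epimers)
Conditions: 12, LiN(iPr)2, THF, −78 °C; then 11, −78 °C; NH4Cl (aq)
Reagents that add atoms: none
Why: Intermolecular aldol addition of the preformed lithium ester enolate to the unhindered aldehyde forms the C13–C14 bond and joins the two fragments; the new carbinol centre is erased in the next step.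

**Step 10**
Reactants: 13 ethyl 19-(tert-butyldiphenylsilyloxy)-13-hydroxy-16-nor-ent-labd-8(17)-en-15-oate
Product: 14 ethyl 19-(tert-butyldiphenylsilyloxy)-13-oxo-16-nor-ent-labd-8(17)-en-15-oate
Conditions: Dess–Martin periodinane, CH2Cl2, 0 °C → rt
Reagents that add atoms: none
Why: Dess–Martin oxidation converts the β-hydroxy ester into the β-keto ester under neutral conditions that leave the alkene and silyl ether alone.

**Step 11**
Reactants: 14 ethyl 19-(tert-butyldiphenylsilyloxy)-13-oxo-16-nor-ent-labd-8(17)-en-15-oate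
Product: 15 ethyl (13E)-19-(tert-butyldiphenylsilyloxy)-13-(trifluoromethylsulfonyloxy)-16-nor-ent-labda-8(17),13-dien-15-oate (OTf trans to CO2Et)
Conditions: Tf2O, Me4NOH (25% aq), hexanes, 5 °C
Reagents that add atoms: triflic anhydride, O=S(=O)(OS(=O)(=O)C(F)(F)F)C(F)(F)F
Why: Stereoselective enol triflation: the non-chelated tetramethylammonium enolate adopts the extended geometry with the enolate oxygen anti to the ester, so O-sulfonylation gives the (E)-enol triflate.

**Step 12**
Reactants: 15 ethyl (13E)-19-(tert-butyldiphenylsilyloxy)-13-(trifluoromethylsulfonyloxy)-16-nor-ent-labda-8(17),13-dien-15-oate; 16 (tributylstannyl)methanol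
Product: 17 ethyl (13E)-19-(tert-butyldiphenylsilyloxy)-16-hydroxy-ent-labda-8(17),13-dien-15-oate
Conditions: 16, Pd(PPh3)4 (cat.), LiCl, 1,4-dioxane, 90 °C
Reagents that add atoms: none
Why: Stille cross-coupling (oxidative addition of zerovalent palladium to the C–OTf bond, transmetalation, reductive elimination) retains the alkene geometry, placing C16 trans to the ester and C12 cis to it, so the alcohol cannot lactonise.

**Step 13**
Reactants: 17 ethyl (13E)-19-(tert-butyldiphenylsilyloxy)-16-hydroxy-ent-labda-8(17),13-dien-15-oate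
Product: 18 ethyl (13E)-16,19-dihydroxy-ent-labda-8(17),13-dien-15-oate
Conditions: Bu4NF, THF, rt → 45 °C
Reagents that add atoms: none
Why: Fluoride-mediated desilylation, driven by the Si–F bond, frees the neopentyl 19-OH without affecting the enoate or the exocyclic alkene.

**Step 14**
Reactants: 18 ethyl (13E)-16,19-dihydroxy-ent-labda-8(17),13-dien-15-oate
Product: 19 (13E)-16,19-dihydroxy-ent-labda-8(17),13-dien-15-oic acid
Conditions: LiOH, THF/MeOH/H2O, 40 °C; then dilute HCl to pH 3, 0 °C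
Reagents that add atoms: lithium hydroxide, [Li+].[OH-]
Why: Saponification of the ethyl ester; base does not disturb the methylene or the enoate geometry, and the trans-disposed 16-OH cannot close a butenolide.

**Step 15**
Reactants: 19 (13E)-16,19-dihydroxy-ent-labda-8(17),13-dien-15-oic acid
Product: 21 (13E)-16,19-diacetoxy-ent-labda-8(17),13-dien-15-oic acid (target), via mixed anhydride 20 (not isolated)
Conditions: Ac2O, pyridine, DMAP (cat.), CH2Cl2, rt; then H2O/THF, rt
Reagents that add atoms: acetic anhydride, CC(=O)OC(C)=O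
Why: DMAP-catalysed acetylation esterifies both primary alcohols, and the acetic mixed anhydride formed at the carboxyl group is hydrolysed selectively by water to return the free acid.

**Compound list**
1 | andrographolide | C=C1CC[C@@H]2[C@](C)(CO)[C@H](O)CC[C@@]2(C)[C@@H]1C/C=C1/C(=O)OC[C@H]1O | starting material
2 | 3,19-O-isopropylideneandrographolide | C=C1CC[C@@H]2[C@]3(C)COC(C)(C)O[C@@H]3CC[C@@]2(C)[C@@H]1C/C=C1/C(=O)OC[C@H]1O | intermediate
3 | 3,19-O-isopropylidene-13,14,15,16-tetranor-ent-labd-8(17)-en-12-al | C=C1CC[C@@H]2[C@]3(C)COC(C)(C)O[C@@H]3CC[C@@]2(C)[C@@H]1CC=O | intermediate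
4 | (methoxymethyl)triphenylphosphonium chloride | COC[P+](c1ccccc1)(c1ccccc1)c1ccccc1.[Cl-] | starting material
5 | 3,19-O-isopropylidene-13-methoxy-14,15,16-trinor-ent-labda-8(17),12-diene (E/Z mixture) | C=C1CC[C@@H]2[C@]3(C)COC(C)(C)O[C@@H]3CC[C@@]2(C)[C@@H]1CC=COC | intermediate
6 | 13,13-dimethoxy-14,15,16-trinor-ent-labd-8(17)-ene-3,19-diol | C=C1CC[C@@H]2[C@](C)(CO)[C@H](O)CC[C@@]2(C)[C@@H]1CCC(OC)OC | intermediate
7 | 19-(tert-butyldiphenylsilyloxy)-13,13-dimethoxy-14,15,16-trinor-ent-labd-8(17)-en-3-ol | C=C1CC[C@@H]2[C@](C)(CO[Si](c3ccccc3)(c3ccccc3)C(C)(C)C)[C@H](O)CC[C@@]2(C)[C@@H]1CCC(OC)OC | intermediate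
8 | potassium O-(C3) dithiocarbonate (xanthate salt) of 7 | C=C1CC[C@@H]2[C@](C)(CO[Si](c3ccccc3)(c3ccccc3)C(C)(C)C)[C@H](OC(=S)[S-])CC[C@@]2(C)[C@@H]1CCC(OC)OC.[K+] | intermediate (not isolated)
9 | O-(C3) S-methyl xanthate of 7 | C=C1CC[C@@H]2[C@](C)(CO[Si](c3ccccc3)(c3ccccc3)C(C)(C)C)[C@H](OC(=S)SC)CC[C@@]2(C)[C@@H]1CCC(OC)OC | intermediate
10 | 19-(tert-butyldiphenylsilyloxy)-13,13-dimethoxy-14,15,16-trinor-ent-labd-8(17)-ene | C=C1CC[C@@H]2[C@](C)(CO[Si](c3ccccc3)(c3ccccc3)C(C)(C)C)CCC[C@@]2(C)[C@@H]1CCC(OC)OC | intermediate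
11 | 19-(tert-butyldiphenylsilyloxy)-14,15,16-trinor-ent-labd-8(17)-en-13-al | C=C1CC[C@@H]2[C@](C)(CO[Si](c3ccccc3)(c3ccccc3)C(C)(C)C)CCC[C@@]2(C)[C@@H]1CCC=O | intermediate
12 | ethyl acetate | CCOC(C)=O | starting material
13 | ethyl 19-(tert-butyldiphenylsilyloxy)-13-hydroxy-16-nor-ent-labd-8(17)-en-15-oate (C13 epimers) | C=C1CC[C@@H]2[C@](C)(CO[Si](c3ccccc3)(c3ccccc3)C(C)(C)C)CCC[C@@]2(C)[C@@H]1CCC(O)CC(=O)OCC | intermediate
14 | ethyl 19-(tert-butyldiphenylsilyloxy)-13-oxo-16-nor-ent-labd-8(17)-en-15-oate | C=C1CC[C@@H]2[C@](C)(CO[Si](c3ccccc3)(c3ccccc3)C(C)(C)C)CCC[C@@]2(C)[C@@H]1CCC(=O)CC(=O)OCC | intermediate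
15 | ethyl (13E)-19-(tert-butyldiphenylsilyloxy)-13-(trifluoromethylsulfonyloxy)-16-nor-ent-labda-8(17),13-dien-15-oate | C=C1CC[C@@H]2[C@](C)(CO[Si](c3ccccc3)(c3ccccc3)C(C)(C)C)CCC[C@@]2(C)[C@@H]1CC/C(OS(=O)(=O)C(F)(F)F)=C\C(=O)OCC | intermediate
16 | (tributylstannyl)methanol | CCCC[Sn](CCCC)(CCCC)CO | starting material
17 | ethyl (13E)-19-(tert-butyldiphenylsilyloxy)-16-hydroxy-ent-labda-8(17),13-dien-15-oate | C=C1CC[C@@H]2[C@](C)(CO[Si](c3ccccc3)(c3ccccc3)C(C)(C)C)CCC[C@@]2(C)[C@@H]1CC/C(CO)=C\C(=O)OCC | intermediate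
18 | ethyl (13E)-16,19-dihydroxy-ent-labda-8(17),13-dien-15-oate | C=C1CC[C@@H]2[C@](C)(CO)CCC[C@@]2(C)[C@@H]1CC/C(CO)=C\C(=O)OCC | intermediate
19 | (13E)-16,19-dihydroxy-ent-labda-8(17),13-dien-15-oic acid | C=C1CC[C@@H]2[C@](C)(CO)CCC[C@@]2(C)[C@@H]1CC/C(CO)=C\C(=O)O | intermediate
20 | acetic (13E)-16,19-diacetoxy-ent-labda-8(17),13-dien-15-oic anhydride | C=C1CC[C@@H]2[C@](C)(COC(C)=O)CCC[C@@]2(C)[C@@H]1CC/C(COC(C)=O)=C\C(=O)OC(C)=O | intermediate (not isolated)
21 | (13E)-16,19-diacetoxy-ent-labda-8(17),13-dien-15-oic acid | C=C1CC[C@@H]2[C@](C)(COC(C)=O)CCC[C@@]2(C)[C@@H]1CC/C(COC(C)=O)=C\C(=O)O | target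

**Totals**
Total step count: 15. Longest linear sequence: 15 steps (1 → 21).

**Three steps most likely to fail**

Step 2 (permanganate may also attack the 8(17)-methylene or over-oxidise the aldehyde). The fallback sets out from 2. Peracid epoxidises only the electron-rich methylene (mCPBA, NaHCO3, CH2Cl2, 0 °C; the conjugated lactone alkene is inert), with oxygen delivered anti to the C10 methyl, giving 8,17-epoxy-3,19-O-isopropylideneandrographolide F1. Ozonolysis of the one remaining alkene (O3, CH2Cl2/MeOH, −78 °C; Me2S) gives the 8,17-epoxy analogue of aldehyde 3 F2. The Wittig reaction of step 3 on F2 gives the 8,17-epoxy analogue of enol ether 5 F3. Deoxygenation of the epoxide with the low-valent tungsten reagent from WCl6 and n-BuLi (THF, −78 °C → rt) restores the methylene and comes back to the route at 5.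

Step 11 (an insufficient E:Z ratio of the enol triflate would give the wrong, lactonising alkene isomer). The fallback sets out from 11 and builds the alkene by syn-carbocupration instead. Ohira–Bestmann homologation (dimethyl (1-diazo-2-oxopropyl)phosphonate, K2CO3, MeOH, rt) gives 19-(tert-butyldiphenylsilyloxy)-15,16-dinor-ent-labd-8(17)-en-13-yne F4. Deprotonation and acylation (n-BuLi, THF, −78 °C; ClCO2Et) give ethyl 19-(tert-butyldiphenylsilyloxy)-16-nor-ent-labd-8(17)-en-13-yn-15-oate F5. Syn addition of the (4-methoxybenzyloxy)methyl cuprate (from Bu3SnCH2OPMB, n-BuLi and CuBr·SMe2, THF, −78 °C, quenched cold) puts the new CH2O group cis to H14 and gives ethyl (13E)-19-(tert-butyldiphenylsilyloxy)-16-(4-methoxybenzyloxy)-ent-labda-8(17),13-dien-15-oate F6. Oxidative removal of the PMB group (DDQ, CH2Cl2/pH 7 buffer) comes back to the route at 17.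

Step 12 (the hydroxymethyl stannane may transfer sluggishly or the alkene may isomerise on heating). The fallback sets out from 15 and brings in C16 as carbon monoxide. Palladium-catalysed reductive carbonylation (Pd(PPh3)4, CO 1 atm, Bu3SnH added slowly, LiCl, THF, 50 °C) gives ethyl (13E)-19-(tert-butyldiphenylsilyloxy)-16-oxo-ent-labda-8(17),13-dien-15-oate F7. Luche 1,2-reduction of the aldehyde (NaBH4, CeCl3·7H2O, MeOH, −40 °C) leaves the ester untouched and comes back to the route at 17.

**Further compounds**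
F1 | step 2 | 8,17-epoxy-3,19-O-isopropylideneandrographolide (epoxide oxygen anti to the C10 methyl) | C1O[C@]12CC[C@@H]3[C@]4(C)COC(C)(C)O[C@@H]4CC[C@@]3(C)[C@@H]2C/C=C2/C(=O)OC[C@H]2O
F2 | step 2 | 8,17-epoxy-3,19-O-isopropylidene-13,14,15,16-tetranor-ent-labdan-12-al | C1O[C@]12CC[C@@H]3[C@]4(C)COC(C)(C)O[C@@H]4CC[C@@]3(C)[C@@H]2CC=O
F3 | step 2 | 8,17-epoxy-3,19-O-isopropylidene-13-methoxy-14,15,16-trinor-ent-labd-12-ene (E/Z mixture) | C1O[C@]12CC[C@@H]3[C@]4(C)COC(C)(C)O[C@@H]4CC[C@@]3(C)[C@@H]2CC=COC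
F4 | step 11 | 19-(tert-butyldiphenylsilyloxy)-15,16-dinor-ent-labd-8(17)-en-13-yne | C=C1CC[C@@H]2[C@](C)(CO[Si](c3ccccc3)(c3ccccc3)C(C)(C)C)CCC[C@@]2(C)[C@@H]1CCC#C
F5 | step 11 | ethyl 19-(tert-butyldiphenylsilyloxy)-16-nor-ent-labd-8(17)-en-13-yn-15-oate | C=C1CC[C@@H]2[C@](C)(CO[Si](c3ccccc3)(c3ccccc3)C(C)(C)C)CCC[C@@]2(C)[C@@H]1CCC#CC(=O)OCC
F6 | step 11 | ethyl (13E)-19-(tert-butyldiphenylsilyloxy)-16-(4-methoxybenzyloxy)-ent-labda-8(17),13-dien-15-oate | C=C1CC[C@@H]2[C@](C)(CO[Si](c3ccccc3)(c3ccccc3)C(C)(C)C)CCC[C@@]2(C)[C@@H]1CC/C(COCc3ccc(OC)cc3)=C\C(=O)OCC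
F7 | step 12 | ethyl (13E)-19-(tert-butyldiphenylsilyloxy)-16-oxo-ent-labda-8(17),13-dien-15-oate | C=C1CC[C@@H]2[C@](C)(CO[Si](c3ccccc3)(c3ccccc3)C(C)(C)C)CCC[C@@]2(C)[C@@H]1CC/C(C=O)=C\C(=O)OCC
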